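**Strategy.** Locants: lactone ring O1, C2–C5; chain C6–C18; furan ring on C18. Everything rests on cutting the 11E,13E-diene at its central bond C12–C13 and removing the methyl group from C11. The feature exploited is that the methyl-branched trisubstituted alkene C11=C12 is a disguised terminal alkyne. In one flask AlMe3 adds syn across the alkyne and the alkenyl metal is cross-coupled to an E-iodoalkene, which creates C11–CH3 and C12–C13 and fixes both geometries. The precursors are silyl ether 6 (C6–C12, 7R, terminal alkyne) and iodide 15 (C13–C18, 15S, furan ring), each from one enantiomer of 3-bromo-2-methylpropan-1-ol. The Z-ylidene tetronic acid ring is added last by aldol–elimination at C6.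

Key step: step 10

Remark on the chemistry (assumption): the target is taken as its 4-hydroxy enol tautomer with 5Z, 7R, 11E, 13E, 15S. In steps 2 and 6 the CIP descriptor flips (S to R, R to S) only because CH2Br becomes a lower-ranked CH2–alkyl group, and no bond at the stereocentre is touched.

**Alkyne half (C6–C12)**

Step 1
Reactants: 1 (2S)-3-bromo-2-methylpropan-1-ol
Product: 2 [(2S)-3-bromo-2-methylpropoxy](tert-butyl)dimethylsilane
Conditions: TBSCl, imidazole, CH2Cl2, 0 °C → rt
Reagents that add atoms: tert-butyldimethylsilyl chloride, CC(C)(C)[Si](C)(C)Cl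
Why: Imidazole-promoted O-silylation of a primary alcohol leaves the C–Br bond and the purchased stereocentre (future C7) untouched.

Step 2
Reactants: 2 [(2S)-3-bromo-2-methylpropoxy](tert-butyl)dimethylsilane; 3 (4-bromobut-1-yn-1-yl)trimethylsilane
Product: 5 tert-butyldimethylsilyl ether of (2R)-2-methyl-7-(trimethylsilyl)hept-6-yn-1-ol, via silylbutynylmagnesium bromide 4 (not isolated)
Conditions: 3 (1.5 equiv), Mg, THF, 40 °C; then 2, Li2CuCl4 (5 mol %), NMP (4 equiv), THF, 0 °C → rt
Reagents that add atoms: none
Why: A copper-catalysed Grignard–primary alkyl bromide coupling (Kochi–Schlosser type, NMP-accelerated) forms C8–C9 by displacement at the carbon next to the stereocentre, and the C–SiMe3 cap removes the acidic alkyne proton that would otherwise quench the Grignard reagent.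

Step 3
Reactants: 5 tert-butyldimethylsilyl ether of (2R)-2-methyl-7-(trimethylsilyl)hept-6-yn-1-ol
Product: 6 tert-butyldimethylsilyl ether of (2R)-2-methylhept-6-yn-1-ol
Conditions: K2CO3 (0.2 equiv), MeOH, rt
Reagents that add atoms: none
Why: Methoxide-catalysed protodesilylation cleaves only the alkynyl C–Si bond, because an acetylide leaves silicon readily whereas the hindered primary TBS ether is inert under these conditions.

**Furan half (C13–C18)**

Step 4
Reactants: 7 (2R)-3-bromo-2-methylpropan-1-ol
Product: 8 [(2R)-3-bromo-2-methylpropoxy](tert-butyl)dimethylsilane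
Conditions: TBSCl, imidazole, CH2Cl2, 0 °C → rt
Reagents that add atoms: tert-butyldimethylsilyl chloride, CC(C)(C)[Si](C)(C)Cl
Why: The same O-silylation as in step 1 is applied to the enantiomeric bromo alcohol, whose stereocentre becomes C15.

Step 5
Reactants: 9 2-(furan-3-yl)ethanol
Product: 10 3-(2-bromoethyl)furan
Conditions: CBr4, PPh3, CH2Cl2, 0 °C
Reagents that add atoms: carbon tetrabromide, BrC(Br)(Br)Br
Why: The Appel reaction turns the primary alcohol into the bromide by SN2 displacement of an oxyphosphonium ion under essentially neutral conditions that the acid-sensitive furan ring tolerates.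

Step 6
Reactants: 10 3-(2-bromoethyl)furan; 8 [(2R)-3-bromo-2-methylpropoxy](tert-butyl)dimethylsilane
Product: 12 tert-butyldimethylsilyl ether of (2S)-5-(furan-3-yl)-2-methylpentan-1-ol, via furylethylmagnesium bromide 11 (not isolated)
Conditions: 10 (1.3 equiv), Mg, THF, rt → 40 °C; then 8, Li2CuCl4 (5 mol %), NMP (4 equiv), THF, 0 °C → rt
Reagents that add atoms: none
Why: The same copper-catalysed Grignard–alkyl bromide coupling forms C16–C17, and making the furylethyl unit the nucleophile avoids the E2 loss of HBr it would suffer as an electrophile.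

Step 7
Reactants: 12 tert-butyldimethylsilyl ether of (2S)-5-(furan-3-yl)-2-methylpentan-1-ol
Product: 13 (2S)-5-(furan-3-yl)-2-methylpentan-1-ol
Conditions: Bu4NF, THF, 0 °C → rt
Reagents that add atoms: none
Why: Fluoride-induced desilylation is driven by the strong Si–F bond and is neutral towards the furan ring and the stereocentre.

Step 8
Reactants: 13 (2S)-5-(furan-3-yl)-2-methylpentan-1-ol
Product: 14 (2S)-5-(furan-3-yl)-2-methylpentanal
Conditions: Dess–Martin periodinane, NaHCO3, CH2Cl2, 0 °C → rt
Reagents that add atoms: none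
Why: Buffered Dess–Martin oxidation stops at the aldehyde and is mild enough that the alpha stereocentre should not enolise and the furan ring should not be oxidised.

Step 9
Reactants: 14 (2S)-5-(furan-3-yl)-2-methylpentanal
Product: 15 3-[(4S,5E)-6-iodo-4-methylhex-5-en-1-yl]furan
Conditions: CrCl2 (6 equiv), CHI3 (2 equiv), dioxane–THF 6:1, 0 °C → rt, dark
Reagents that add atoms: iodoform, IC(I)I
Why: In the Takai olefination CrCl2 reduces CHI3 to a geminal dichromium species that adds to the aldehyde and eliminates through the less crowded arrangement to the E-iodoalkene, while the non-basic medium spares the alpha stereocentre C15.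

**Union**

Step 10
Reactants: 6 tert-butyldimethylsilyl ether of (2R)-2-methylhept-6-yn-1-ol; 16 trimethylaluminium; 15 3-[(4S,5E)-6-iodo-4-methylhex-5-en-1-yl]furan
Product: 19 tert-butyldimethylsilyl ether of (2R,6E,8E,10S)-13-(furan-3-yl)-2,6,10-trimethyltrideca-6,8-dien-1-ol, via alkenyldimethylalane 17 (not isolated), via alkenylzinc chloride 18 (not isolated)
Conditions: 6 (1.3 equiv), AlMe3 (2.6 equiv), Cp2ZrCl2 (0.3 equiv), ClCH2CH2Cl, 0 °C → rt; volatiles off in vacuo; THF, ZnCl2 (1.3 equiv), then 15 (1.0 equiv), Pd(PPh3)4 (5 mol %), rt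
Reagents that add atoms: trimethylaluminium (16), C[Al](C)C
Why: Cp2ZrCl2 and AlMe3 form a polarised methylzirconium–aluminium species that delivers CH3 and metal to the same face of the terminal alkyne of 6, CH3 to the internal carbon C11 and metal to the free terminus C12, and Zr-to-Al exchange releases the E-alkenylalane 17 and returns the catalyst. Once surplus AlMe3 has been pumped off, ZnCl2 converts 17 into alkenylzinc chloride 18, zerovalent palladium from Pd(PPh3)4 inserts into the C13–I bond of 15 to give a divalent alkenylpalladium iodide, and transmetalation followed by reductive elimination forms C12–C13 with retention at both alkenes. The closest known reaction type is this very tandem, Negishi zirconium-catalysed methylalumination followed by palladium-catalysed alkenyl–alkenyl Negishi coupling assisted by ZnCl2. No ring is closed and no stereocentre is created; 11E follows from the syn addition and 13E from the geometry stored in 15, while C7 and C15 take no part in any bond change and should keep their configuration. The selectivities needed are regiocontrol of the carbometalation, secured by the unbranched C10 methylene and the unhindered terminus, and alkenyl rather than methyl transfer, secured by removing free AlMe3 and by the faster migration of sp2 groups from aluminium through zinc to palladium. The TBS ether tolerates AlMe3, and the acid-sensitive furan ring enters the flask only with the iodide, after the strongly Lewis-acidic stage has ended.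

**Endgame**

Step 11
Reactants: 19 tert-butyldimethylsilyl ether of (2R,6E,8E,10S)-13-(furan-3-yl)-2,6,10-trimethyltrideca-6,8-dien-1-ol
Product: 20 (2R,6E,8E,10S)-13-(furan-3-yl)-2,6,10-trimethyltrideca-6,8-dien-1-ol
Conditions: Bu4NF, THF, 0 °C → rt
Reagents that add atoms: none
Why: Fluoride desilylation frees the C6 alcohol without acid, so the diene and the furan ring should stay intact.

Step 12
Reactants: 20 (2R,6E,8E,10S)-13-(furan-3-yl)-2,6,10-trimethyltrideca-6,8-dien-1-ol
Product: 21 (2R,6E,8E,10S)-13-(furan-3-yl)-2,6,10-trimethyltrideca-6,8-dienal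
Conditions: Dess–Martin periodinane, NaHCO3, CH2Cl2, 0 °C → rt; used at once
Reagents that add atoms: none
Why: Buffered Dess–Martin oxidation is chemoselective for the primary alcohol over the diene and furan and should not epimerise C7 when the aldehyde is carried on directly.

Step 13
Reactants: 22 4-hydroxy-3-methylfuran-2(5H)-one (3-methyltetronic acid)
Product: 23 4-methoxy-3-methylfuran-2(5H)-one
Conditions: Me2SO4, K2CO3, acetone, reflux
Reagents that add atoms: dimethyl sulfate, COS(=O)(=O)OC
Why: O-alkylation of the tetronate anion with a hard methylating agent favours the 4-oxygen and masks the acidic enol so that C5 can be deprotonated cleanly in the next step.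

Step 14
Reactants: 23 4-methoxy-3-methylfuran-2(5H)-one; 21 (2R,6E,8E,10S)-13-(furan-3-yl)-2,6,10-trimethyltrideca-6,8-dienal
Product: 25 5-[(2R,6E,8E,10S)-13-(furan-3-yl)-1-hydroxy-2,6,10-trimethyltrideca-6,8-dien-1-yl]-4-methoxy-3-methylfuran-2(5H)-one as a mixture of C5/C6 epimers, via lithium furanolate 24 (not isolated)
Conditions: 23 (1.3 equiv), LiN(i-Pr)2 (1.3 equiv), THF, −78 °C; then 21, −78 °C; aq NH4Cl
Reagents that add atoms: none
Why: The vinylogous aldol addition of the C5-lithiated methyl tetronate forms C5–C6 quickly at low temperature so that C7 should not epimerise, and the two new centres C5 and C6 need no control because both are erased in step 15.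

Step 15
Reactants: 25 aldol adduct (C5/C6 epimer mixture)
Product: 27 (5Z)-5-[(2R,6E,8E,10S)-13-(furan-3-yl)-2,6,10-trimethyltrideca-6,8-dien-1-ylidene]-4-methoxy-3-methylfuran-2(5H)-one, via C6 mesylate 26 (not isolated)
Conditions: MsCl, Et3N, CH2Cl2, 0 °C; then DBU, 0 °C → rt
Reagents that add atoms: none
Why: Mesylation followed by E1cB elimination through the acidic C5–H gives the exocyclic alkene, and the Z isomer should prevail from both epimers because it places the branched C7 substituent beside O1 and away from the 4-methoxy group.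

Step 16
Reactants: 27 (5Z)-ylidene methyl tetronate
Product: 28 (5Z)-5-[(2R,6E,8E,10S)-13-(furan-3-yl)-2,6,10-trimethyltrideca-6,8-dien-1-ylidene]-4-hydroxy-3-methylfuran-2(5H)-one (CNP0223721.1)
Conditions: NaSEt (3 equiv), DMF, rt → 45 °C; then cold 1 M HCl to pH 3
Reagents that add atoms: none
Why: Thiolate SN2 demethylation attacks the O-methyl carbon and expels the stabilised tetronate anion, a leaving group comparable to a carboxylate, under non-acidic and non-oxidising conditions that suit the furan, the diene and the Z-ylidene unit.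

**Compound list**

1 | (2S)-3-bromo-2-methylpropan-1-ol | OC[C@H](C)CBr | starting material
2 | [(2S)-3-bromo-2-methylpropoxy](tert-butyl)dimethylsilane | CC(C)(C)[Si](C)(C)OC[C@H](C)CBr | intermediate
3 | (4-bromobut-1-yn-1-yl)trimethylsilane | C[Si](C)(C)C#CCCBr | starting material
4 | [4-(trimethylsilyl)but-3-yn-1-yl]magnesium bromide (not isolated) | C[Si](C)(C)C#CCC[Mg]Br | intermediate
5 | tert-butyldimethylsilyl ether of (2R)-2-methyl-7-(trimethylsilyl)hept-6-yn-1-ol | CC(C)(C)[Si](C)(C)OC[C@H](C)CCCC#C[Si](C)(C)C | intermediate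
6 | tert-butyldimethylsilyl ether of (2R)-2-methylhept-6-yn-1-ol | CC(C)(C)[Si](C)(C)OC[C@H](C)CCCC#C | intermediate
7 | (2R)-3-bromo-2-methylpropan-1-ol | OC[C@@H](C)CBr | starting material
8 | [(2R)-3-bromo-2-methylpropoxy](tert-butyl)dimethylsilane | CC(C)(C)[Si](C)(C)OC[C@@H](C)CBr | intermediate
9 | 2-(furan-3-yl)ethanol | OCCc1ccoc1 | starting material
10 | 3-(2-bromoethyl)furan | BrCCc1ccoc1 | intermediate
11 | [2-(furan-3-yl)ethyl]magnesium bromide (not isolated) | Br[Mg]CCc1ccoc1 | intermediate
12 | tert-butyldimethylsilyl ether of (2S)-5-(furan-3-yl)-2-methylpentan-1-ol | CC(C)(C)[Si](C)(C)OC[C@@H](C)CCCc1ccoc1 | intermediate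
13 | (2S)-5-(furan-3-yl)-2-methylpentan-1-ol | OC[C@@H](C)CCCc1ccoc1 | intermediate
14 | (2S)-5-(furan-3-yl)-2-methylpentanal | O=C[C@@H](C)CCCc1ccoc1 | intermediate
15 | 3-[(4S,5E)-6-iodo-4-methylhex-5-en-1-yl]furan | I/C=C/[C@@H](C)CCCc1ccoc1 | intermediate
16 | trimethylaluminium | C[Al](C)C | starting material
17 | (E)-alkenyldimethylalane from 6, Al on C12, CH3 on C11 (not isolated) | CC(C)(C)[Si](C)(C)OC[C@H](C)CCC/C(C)=C/[Al](C)C | intermediate
18 | (E)-alkenylzinc chloride from 17 (not isolated) | CC(C)(C)[Si](C)(C)OC[C@H](C)CCC/C(C)=C/[Zn]Cl | intermediate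
19 | tert-butyldimethylsilyl ether of (2R,6E,8E,10S)-13-(furan-3-yl)-2,6,10-trimethyltrideca-6,8-dien-1-ol | CC(C)(C)[Si](C)(C)OC[C@H](C)CCC/C(C)=C/C=C/[C@@H](C)CCCc1ccoc1 | intermediate
20 | (2R,6E,8E,10S)-13-(furan-3-yl)-2,6,10-trimethyltrideca-6,8-dien-1-ol | OC[C@H](C)CCC/C(C)=C/C=C/[C@@H](C)CCCc1ccoc1 | intermediate
21 | (2R,6E,8E,10S)-13-(furan-3-yl)-2,6,10-trimethyltrideca-6,8-dienal | O=C[C@H](C)CCC/C(C)=C/C=C/[C@@H](C)CCCc1ccoc1 | intermediate
22 | 4-hydroxy-3-methylfuran-2(5H)-one | CC1=C(O)COC1=O | starting material
23 | 4-methoxy-3-methylfuran-2(5H)-one | CC1=C(OC)COC1=O | intermediate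
24 | lithium 4-methoxy-3-methylfuran-2-olate (not isolated) | [Li+].[O-]c1occ(OC)c1C | intermediate
25 | 5-[(2R,6E,8E,10S)-13-(furan-3-yl)-1-hydroxy-2,6,10-trimethyltrideca-6,8-dien-1-yl]-4-methoxy-3-methylfuran-2(5H)-one, C5/C6 epimers | CC1=C(OC)C(OC1=O)C(O)[C@H](C)CCC/C(C)=C/C=C/[C@@H](C)CCCc2ccoc2 | intermediate
26 | C6 methanesulfonate of 25 (not isolated) | CC1=C(OC)C(OC1=O)C(OS(C)(=O)=O)[C@H](C)CCC/C(C)=C/C=C/[C@@H](C)CCCc2ccoc2 | intermediate
27 | (5Z)-5-[(2R,6E,8E,10S)-13-(furan-3-yl)-2,6,10-trimethyltrideca-6,8-dien-1-ylidene]-4-methoxy-3-methylfuran-2(5H)-one | CC1=C(OC)/C(=C/[C@H](C)CCC/C(C)=C/C=C/[C@@H](C)CCCc2ccoc2)OC1=O | intermediate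
28 | (5Z)-5-[(2R,6E,8E,10S)-13-(furan-3-yl)-2,6,10-trimethyltrideca-6,8-dien-1-ylidene]-4-hydroxy-3-methylfuran-2(5H)-one | CC1=C(O)/C(=C/[C@H](C)CCC/C(C)=C/C=C/[C@@H](C)CCCc2ccoc2)OC1=O | target

**Step count.** Total: 16 steps. Longest linear sequence: 11 steps (7 → 8 → 12 → 13 → 14 → 15 → 19 → 20 → 21 → 25 → 27 → 28; steps 4, 6–12, 14–16).

**Steps most likely to fail**

Step 10. The carbometalation may stall or lose regiocontrol. Methyl may be handed to palladium in place of the alkenyl group. Homocoupling may consume the iodide.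
The fallback sets out from 6 and 14 and comes back at 19. It separates the two events and moves the coupling from zinc to boron.
- Alane 17, made from 6 as before, is quenched with I2 in THF at −30 °C to give the tert-butyldimethylsilyl ether of (2R,6E)-7-iodo-2,6-dimethylhept-6-en-1-ol F1, which can be freed from any regioisomer by chromatography.
- Aldehyde 14 is homologated with Cl2CHBpin, CrCl2 and LiI (the boron variant of the Takai olefination) to 2-[(1E,3S)-6-(furan-3-yl)-3-methylhex-1-en-1-yl]-4,4,5,5-tetramethyl-1,3,2-dioxaborolane F2.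
- Suzuki–Miyaura coupling of the two (PdCl2(dppf), K3PO4, THF–H2O, rt) should give 19 with retention at both alkenes and with no methyl–metal species present.

Step 16. The thiolate may add to C4 or C6 of the cross-conjugated tetronate instead of attacking the methyl group. Prolonged heating may erode the 5Z geometry or the C7 configuration.
The fallback sets out from 22 and 21 and comes back at 28. It replaces the methyl group with a fluoride-labile one, so that no nucleophile has to attack the tetronate.
- Mitsunobu O-alkylation of 22 with 2-(trimethylsilyl)ethanol (DIAD, PPh3, THF) should give 3-methyl-4-[2-(trimethylsilyl)ethoxy]furan-2(5H)-one F3.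
- LiN(i-Pr)2 at −78 °C converts it into lithium 3-methyl-4-[2-(trimethylsilyl)ethoxy]furan-2-olate F4, which adds to 21 to give the silylethyl-protected aldol adduct F5.
- MsCl/Et3N gives the corresponding C6 mesylate F6, and DBU gives the (5Z)-ylidene silylethyl tetronate F7.
- Bu4NF in THF at rt then fragments the silylethyl group and, after mild acidification, should give 28.

Step 9. The elimination from the chromium adduct may be incompletely E-selective. Slow conversion of the branched aldehyde in the presence of Lewis-acidic trivalent chromium salts may allow partial epimerisation at C15. Either fault would be carried into the diene.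
The fallback sets out from 14 and comes back at 15. It derives the geometry from a syn hydrometalation instead of an olefination.
- Homologation with dimethyl (1-diazo-2-oxopropyl)phosphonate (K2CO3, MeOH, 0 °C) should give 3-[(4S)-4-methylhex-5-yn-1-yl]furan F8.
- Cp2Zr(H)Cl in THF adds syn with zirconium at the terminus to give the (E)-alkenylzirconocene chloride F9.
- Iodinolysis with I2 at 0 °C replaces zirconium with retention to give 15.

**Further compounds**

F1 | step 10 | tert-butyldimethylsilyl ether of (2R,6E)-7-iodo-2,6-dimethylhept-6-en-1-ol | CC(C)(C)[Si](C)(C)OC[C@H](C)CCC/C(C)=C/I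
F2 | step 10 | 2-[(1E,3S)-6-(furan-3-yl)-3-methylhex-1-en-1-yl]-4,4,5,5-tetramethyl-1,3,2-dioxaborolane | CC1(C)OB(/C=C/[C@@H](C)CCCc2ccoc2)OC1(C)C
F3 | step 16 | 3-methyl-4-[2-(trimethylsilyl)ethoxy]furan-2(5H)-one | CC1=C(OCC[Si](C)(C)C)COC1=O
F4 | step 16 | lithium 3-methyl-4-[2-(trimethylsilyl)ethoxy]furan-2-olate | [Li+].[O-]c1occ(OCC[Si](C)(C)C)c1C
F5 | step 16 | 5-[(2R,6E,8E,10S)-13-(furan-3-yl)-1-hydroxy-2,6,10-trimethyltrideca-6,8-dien-1-yl]-3-methyl-4-[2-(trimethylsilyl)ethoxy]furan-2(5H)-one, C5/C6 epimers | CC1=C(OCC[Si](C)(C)C)C(OC1=O)C(O)[C@H](C)CCC/C(C)=C/C=C/[C@@H](C)CCCc2ccoc2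
F6 | step 16 | C6 methanesulfonate of F5 | CC1=C(OCC[Si](C)(C)C)C(OC1=O)C(OS(C)(=O)=O)[C@H](C)CCC/C(C)=C/C=C/[C@@H](C)CCCc2ccoc2
F7 | step 16 | (5Z)-5-[(2R,6E,8E,10S)-13-(furan-3-yl)-2,6,10-trimethyltrideca-6,8-dien-1-ylidene]-3-methyl-4-[2-(trimethylsilyl)ethoxy]furan-2(5H)-one | CC1=C(OCC[Si](C)(C)C)/C(=C/[C@H](C)CCC/C(C)=C/C=C/[C@@H](C)CCCc2ccoc2)OC1=O
F8 | step 9 | 3-[(4S)-4-methylhex-5-yn-1-yl]furan | C#C[C@@H](C)CCCc1ccoc1
F9 | step 9 | chlorobis(cyclopentadienyl)[(1E,3S)-6-(furan-3-yl)-3-methylhex-1-en-1-yl]zirconium | Cl[Zr](/C=C/[C@@H](C)CCCc1ccoc1)(C1C=CC=C1)C1C=CC=C1
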